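## Retrosynthetic overview

1. Tail: the C3''–C4'' bond of the octadecanoate is made on the finished core. A pentadecyl radical (palmitic acid minus CO2) adds to an acrylate ester at O4' in a decarboxylative Giese reaction.
2. Enabling feature: the ester carbonyl C1'' lies two atoms from C3''. C2''–C3'' can therefore be carried one oxidation level higher as an acrylate. Its terminus C3'' is the only electron-poor alkene carbon once the exocyclic C11=C13 of the α-methylene-γ-butyrolactone ring is parked as its Me2NH adduct. The trisubstituted C1=C10 and C4=C5 of the ten-membered ring are electron-rich and inert to alkyl radicals.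
3. Ten-membered carbocycle (second ring): C9–C10 by intramolecular Nozaki–Hiyama–Kishi addition of a (Z)-alkenyl iodide to an α-acyloxy aldehyde. This sets C9 and leaves 9-OH free beside the 8-ester.
4. 8-Ester and C8: the linker acid is placed on the primary O9, then moved to O8 with inversion through a 1,3-dioxolan-2-ylium ion.
5. γ-Lactone (first ring), C6 and C7: Cr(II) 2-(methoxycarbonyl)allylation of a geranyl acetate-derived enal with a bromide from (S)-glyceraldehyde acetonide, then lactonisation. C3' is bought in (S)-3-bromo-2-methylpropan-1-ol.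

Key step: step 20

Remark: germacrane numbering is used for the core (C6 lactone carbinol, C7 fusion carbon bearing C11, C8 ester carbinol, C9 free carbinol, C12 lactone C=O, C11=C13 exocyclic methylene), C1'–C4' for the 3-methylbutanoate linker and C1''–C18'' for the octadecanoate. The carbinol centre of 10 and C11 of 29, 30 and 35–37 arise as inconsequential epimer mixtures, return to sp2 later, and are left undefined in the SMILES.

## Route

Step 1
Reactants: 1 geranyl acetate
Product: 2 6,7-epoxygeranyl acetate (racemic epoxide)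
Conditions: mCPBA (1.0 equiv), CH2Cl2, 0 °C
Reagents that add atoms: mCPBA, O=C(OO)c1cccc(Cl)c1
Why: Prilezhaev epoxidation takes the electron-rich 6,7-alkene because the 2,3-alkene is deactivated by the allylic acetate; the epoxide stereocentre is destroyed in step 2.

Step 2
Reactants: 2 6,7-epoxygeranyl acetate
Product: 4 (2E)-3-methyl-6-oxohex-2-en-1-yl acetate, via 6,7-diol 3 (not isolated)
Conditions: H5IO6, THF/H2O, 0 °C
Reagents that add atoms: water, O (retained only in 3)
Why: Acid-assisted epoxide hydrolysis followed by Malaprade glycol cleavage removes the isopropylidene end as acetone and leaves the E-alkene and the acetate untouched.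

Step 3
Reactants: 4 (2E)-3-methyl-6-oxohex-2-en-1-yl acetate
Product: 5 (2E,6Z)-7-iodo-3-methylocta-2,6-dien-1-yl acetate
Conditions: EtPPh3I, n-BuLi, THF, rt; I2, −78 °C; NaHMDS, −20 °C; then 4, −78 to −20 °C
Reagents that add atoms: ethyltriphenylphosphonium iodide, CC[P+](c1ccccc1)(c1ccccc1)c1ccccc1.[I-]; iodine, II
Why: Stork–Zhao-type Wittig olefination with the α-iodoethylidene ylide is kinetically Z-selective (iodine cis to the chain), which fixes the later C1=C10 geometry with C2 and C9 cis.

Step 4
Reactants: 5 (2E,6Z)-7-iodo-3-methylocta-2,6-dien-1-yl acetate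
Product: 6 (2E,6Z)-7-iodo-3-methylocta-2,6-dien-1-ol
Conditions: K2CO3 (cat.), MeOH, rt
Reagents that add atoms: none
Why: Base-catalysed transesterification (Zemplén type) removes only the acetate and touches neither alkene.

Step 5
Reactants: 6 (2E,6Z)-7-iodo-3-methylocta-2,6-dien-1-ol
Product: 7 (2E,6Z)-7-iodo-3-methylocta-2,6-dienal
Conditions: MnO2, CH2Cl2, rt
Reagents that add atoms: none
Why: MnO2 oxidises the allylic alcohol to the enal under neutral conditions without E/Z scrambling and without touching the alkenyl iodide.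

Step 6
Reactants: 8 (4S)-2,2-dimethyl-1,3-dioxolane-4-carbaldehyde; 9 methyl acrylate
Product: 10 methyl 2-{[(4S)-2,2-dimethyl-1,3-dioxolan-4-yl](hydroxy)methyl}prop-2-enoate (carbinol epimers)
Conditions: DABCO (0.5 equiv), dioxane/H2O 1:1, rt
Reagents that add atoms: none
Why: Morita–Baylis–Hillman reaction joins C7 to C11; the new carbinol centre becomes sp2 in step 7 and the bought C8 centre is retained.

Step 7
Reactants: 10 Morita–Baylis–Hillman adduct
Product: 11 methyl (2Z)-2-(bromomethyl)-3-[(4R)-2,2-dimethyl-1,3-dioxolan-4-yl]prop-2-enoate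
Conditions: NBS, Me2S, CH2Cl2, 0 °C to rt
Reagents that add atoms: N-bromosuccinimide, O=C1CCC(=O)N1Br
Why: Corey–Kim-type activation to the alkoxysulfonium salt and SN2' attack of bromide give the favoured (Z)-2-(bromomethyl)enoate (C8 cis to CH2Br) under non-acidic conditions that spare the acetonide.

Step 8
Reactants: 11 methyl (2Z)-2-(bromomethyl)-3-[(4R)-2,2-dimethyl-1,3-dioxolan-4-yl]prop-2-enoate; 7 (2E,6Z)-7-iodo-3-methylocta-2,6-dienal
Product: 14 cis-lactone acetonide (4S,5S)-4-[(4R)-2,2-dimethyl-1,3-dioxolan-4-yl]-5-[(1E,5Z)-6-iodo-2-methylhepta-1,5-dien-1-yl]-3-methylideneoxolan-2-one, via allylchromium reagent 12 (not isolated), via syn hydroxy ester 13 (not isolated)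
Conditions: CrCl2 (nickel-free, 3 equiv), THF, 0 °C to rt; aqueous work-up; PPTS (cat.), toluene, 60 °C
Reagents that add atoms: chromium(II) chloride, Cl[Cr]Cl (retained only in 12)
Why: In this Nozaki–Hiyama 2-(alkoxycarbonyl)allylation, reagent 12 keeps C8 cis to CH2Cr and adds at C7 through a Zimmerman–Traxler chair to give the syn adduct (hence H6/H7 cis), the aldehyde approaching the C7=C11 face anti to the C8–O bond of the A(1,3)-locked dioxolane (C8–H eclipsing the alkene), and acid-catalysed transesterification then closes the γ-lactone.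

Step 9
Reactants: 14 cis-lactone acetonide
Product: 15 (4R,5S)-4-[(1R)-1,2-dihydroxyethyl]-5-[(1E,5Z)-6-iodo-2-methylhepta-1,5-dien-1-yl]-3-methylideneoxolan-2-one
Conditions: AcOH/THF/H2O, 40 °C
Reagents that add atoms: none
Why: Mild acetal hydrolysis frees the C8/C9 diol under conditions too weak to ionise the allylic C6–O bond or to translactonise.

Step 10
Reactants: 16 (S)-3-bromo-2-methylpropan-1-ol
Product: 17 (S)-(3-bromo-2-methylpropoxy)(tert-butyl)diphenylsilane
Conditions: TBDPSCl, imidazole, CH2Cl2, rt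
Reagents that add atoms: tert-butyl(chloro)diphenylsilane, CC(C)(C)[Si](Cl)(c1ccccc1)c1ccccc1
Why: Standard silylation protects the later O4' with a group that survives steps 11–15.

Step 11
Reactants: 17 (S)-(3-bromo-2-methylpropoxy)(tert-butyl)diphenylsilane
Product: 19 (3R)-4-[(tert-butyldiphenylsilyl)oxy]-3-methylbutanoic acid, via Grignard reagent 18 (not isolated)
Conditions: Mg, THF, reflux; CO2, −20 °C; 1 M HCl
Reagents that add atoms: magnesium, [Mg] (retained only in 18); carbon dioxide, O=C=O
Why: Grignard carboxylation adds C1' without touching the β-stereocentre C3', whose descriptor changes from S to R only through the priority switch.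

Step 12
Reactants: 15 lactone diol; 19 (3R)-4-[(tert-butyldiphenylsilyl)oxy]-3-methylbutanoic acid
Product: 20 O9 ester (2R)-2-hydroxy-2-[(2S,3R)-2-[(1E,5Z)-6-iodo-2-methylhepta-1,5-dien-1-yl]-4-methylidene-5-oxooxolan-3-yl]ethyl (3R)-4-[(tert-butyldiphenylsilyl)oxy]-3-methylbutanoate
Conditions: DIC, DMAP (cat.), CH2Cl2, −20 to 0 °C
Reagents that add atoms: none
Why: Steglich esterification at low temperature acylates the unhindered primary O9–H in preference to the secondary O8–H, which is flanked by the branched C7.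

Step 13
Reactants: 20 O9 ester
Product: 24 O8 ester (1S)-2-hydroxy-1-[(2S,3S)-2-[(1E,5Z)-6-iodo-2-methylhepta-1,5-dien-1-yl]-4-methylidene-5-oxooxolan-3-yl]ethyl (3R)-4-[(tert-butyldiphenylsilyl)oxy]-3-methylbutanoate, via C8 triflate 21 (not isolated), via dioxolan-2-ylium triflate 22 (not isolated), via hemiorthoester 23 (not isolated)
Conditions: Tf2O, 2,6-lutidine, CH2Cl2, −40 to 0 °C; then THF/H2O, 0 °C to rt
Reagents that add atoms: trifluoromethanesulfonic anhydride, O=S(=O)(OS(=O)(=O)C(F)(F)F)C(F)(F)F (retained only in 21 and 22); water, O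
Why: By neighbouring-group participation the O9 ester carbonyl displaces the C8 triflate from the rear (inversion, R to S), and kinetic hydrolysis of the 1,3-dioxolan-2-ylium ion via the hemiorthoester releases the primary O9–H and leaves the acyl group on O8, as in the wet Woodward–Prévost reaction and the orthoester route to secondary monoesters of 1,2-diols.

Step 14
Reactants: 24 O8 ester with free primary alcohol
Product: 25 α-acyloxy aldehyde (1S)-2-oxo-1-[(2S,3S)-2-[(1E,5Z)-6-iodo-2-methylhepta-1,5-dien-1-yl]-4-methylidene-5-oxooxolan-3-yl]ethyl (3R)-4-[(tert-butyldiphenylsilyl)oxy]-3-methylbutanoate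
Conditions: DMP, CH2Cl2, 0 °C to rt, used at once
Reagents that add atoms: none
Why: Dess–Martin oxidation works fast and without base, so neither O8-to-O9 acyl migration nor epimerisation at C8 should intervene.

Step 15
Reactants: 25 α-acyloxy aldehyde
Product: 27 (6S,7S,8S,9R,1(10)Z,4E)-8-{[(3R)-4-(tert-butyldiphenylsilyloxy)-3-methylbutanoyl]oxy}-9-hydroxygermacra-1(10),4,11(13)-trien-12,6-olide, via alkenylchromium species 26 (not isolated)
Conditions: CrCl2 (excess), NiCl2 (cat.), DMSO/THF, rt, slow addition to 2 mM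
Reagents that add atoms: chromium(II) chloride, Cl[Cr]Cl (retained only in 26)
Why: Intramolecular Nozaki–Hiyama–Kishi reaction (Ni insertion into C–I with retention of the Z geometry, transmetalation to Cr(III), carbonyl addition) closes the ten-membered ring at C9–C10, and polar Felkin–Anh attack anti to the C8–O(acyl) bond should give the 8,9-anti (9R) alcohol.

Step 16
Reactants: 27 silylated macrocycle
Product: 28 (6S,7S,8S,9R,1(10)Z,4E)-9-hydroxy-8-{[(3R)-4-hydroxy-3-methylbutanoyl]oxy}germacra-1(10),4,11(13)-trien-12,6-olide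
Conditions: HF·pyridine, pyridine, THF, 0 °C to rt
Reagents that add atoms: none
Why: Buffered fluoride desilylation frees O4'–H without the basic conditions that would move the 8-acyl group.

Step 17
Reactants: 28 macrocyclic diol
Product: 29 13-(dimethylamino)-11,13-dihydro derivative of 28
Conditions: Me2NH (2 M in THF), EtOH, 0 °C
Reagents that add atoms: dimethylamine, CNC
Why: Aza-Michael addition to C13 of the strained s-cis enoate is the classical reversible protection of α-methylene-γ-butyrolactones, and the C11 centre it creates is erased in step 21.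

Step 18
Reactants: 29 amine-masked diol
Product: 30 O4' acrylate of 29
Conditions: acryloyl chloride (1.05 equiv), i-Pr2NEt, CH2Cl2, −78 to −40 °C
Reagents that add atoms: acryloyl chloride, C=CC(=O)Cl
Why: Kinetic acylation selects the primary O4'–H over the secondary allylic 9-OH, which is shielded by C10 and the 8-ester.

Step 19
Reactants: 31 palmitic acid; 32 N-hydroxyphthalimide
Product: 33 1,3-dioxoisoindolin-2-yl hexadecanoate
Conditions: DIC, DMAP (cat.), CH2Cl2, rt
Reagents that add atoms: none
Why: Carbodiimide (Steglich-type) coupling turns the feedstock acid into its redox-active ester.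

Step 20
Reactants: 30 O4' acrylate; 33 1,3-dioxoisoindolin-2-yl hexadecanoate
Product: 36 13-(dimethylamino)-11,13-dihydro derivative of the target, via pentadecyl radical 34 (not isolated), via alpha-ester radical 35 (not isolated)
Conditions: 33 (2 equiv), Hantzsch ester (2.5 equiv), Ru(bpy)3(PF6)2 (1 mol %), CH2Cl2 (0.02 M in 30), 450 nm LEDs, rt, degassed
Reagents that add atoms: none
Why: Ru(I), formed when the Hantzsch ester quenches excited Ru(II), transfers one electron to 33, whose radical anion cleaves at N–O and loses CO2 to give the primary, nucleophilic radical 34; this adds to the unsubstituted terminus C3'' of the acrylate (the new C3''–C4'' bond), and radical 35 takes a hydrogen atom from the Hantzsch ester to give 36. The closest known reaction type is the reductive decarboxylative Giese addition of N-(acyloxy)phthalimides to acrylates under photoredox/Hantzsch ester conditions, which is established for primary alkyl radicals. No ring is closed and no stereocentre is created, and the existing centres C6, C7, C8, C9 and C3' are not touched because no strong acid, base or hydride is present. The step needs site selectivity among the C=C bonds: polarity matching sends the nucleophilic radical to the only electron-poor alkene left, since C11=C13 of the lactone ring is stored as the β-amino adduct and the electron-rich trisubstituted C1=C10 and C4=C5 add alkyl radicals far more slowly. Telomerisation is held back by dilution and by the excess of 33 and hydrogen donor, the Hantzsch ester should be oxidised in preference to the inductively deactivated C13 amine, and the free 9-OH needs no protection. In one operation 15 of the 38 carbons are delivered from a feedstock fatty acid to a precursor that carries only a three-carbon acrylate.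

Step 21
Reactants: 36 amine-masked stearate
Product: 38 target CNP0114940.1, via trimethylammonium iodide 37 (not isolated)
Conditions: MeI, THF, rt; concentrate; sat. aq. NaHCO3/CH2Cl2, rt
Reagents that add atoms: iodomethane, CI (retained only in 37)
Why: Menshutkin quaternisation followed by bicarbonate-induced E1cB (Hofmann-type) loss of trimethylamine regenerates C11=C13 under conditions too mild to hydrolyse or shift any of the esters.

## Compound list

1 | geranyl acetate, (2E)-3,7-dimethylocta-2,6-dien-1-yl acetate | CC(C)=CCC/C(C)=C/COC(C)=O | starting material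
2 | 6,7-epoxygeranyl acetate (racemic epoxide) | CC1(C)OC1CC/C(C)=C/COC(C)=O | intermediate
3 | (2E)-6,7-dihydroxy-3,7-dimethyloct-2-en-1-yl acetate (racemic) | CC(C)(O)C(O)CC/C(C)=C/COC(C)=O | intermediate (not isolated)
4 | (2E)-3-methyl-6-oxohex-2-en-1-yl acetate | O=CCC/C(C)=C/COC(C)=O | intermediate
5 | (2E,6Z)-7-iodo-3-methylocta-2,6-dien-1-yl acetate | C/C(I)=C/CC/C(C)=C/COC(C)=O | intermediate
6 | (2E,6Z)-7-iodo-3-methylocta-2,6-dien-1-ol | C/C(I)=C/CC/C(C)=C/CO | intermediate
7 | (2E,6Z)-7-iodo-3-methylocta-2,6-dienal | C/C(I)=C/CC/C(C)=C/C=O | intermediate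
8 | (4S)-2,2-dimethyl-1,3-dioxolane-4-carbaldehyde | O=C[C@@H]1COC(C)(C)O1 | starting material
9 | methyl acrylate | C=CC(=O)OC | starting material
10 | methyl 2-{[(4S)-2,2-dimethyl-1,3-dioxolan-4-yl](hydroxy)methyl}prop-2-enoate (carbinol epimers) | C=C(C(=O)OC)C(O)[C@@H]1COC(C)(C)O1 | intermediate
11 | methyl (2Z)-2-(bromomethyl)-3-[(4R)-2,2-dimethyl-1,3-dioxolan-4-yl]prop-2-enoate | COC(=O)/C(CBr)=C/[C@@H]1COC(C)(C)O1 | intermediate
12 | allylchromium(III) dichloride derived from 11 | COC(=O)/C(C[Cr](Cl)Cl)=C/[C@@H]1COC(C)(C)O1 | intermediate (not isolated)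
13 | methyl (3S,4S,5E,9Z)-3-[(4R)-2,2-dimethyl-1,3-dioxolan-4-yl]-4-hydroxy-10-iodo-6-methyl-2-methylideneundeca-5,9-dienoate | COC(=O)C(=C)[C@@H]([C@@H](O)/C=C(\C)CC/C=C(/C)I)[C@@H]1COC(C)(C)O1 | intermediate (not isolated)
14 | (4S,5S)-4-[(4R)-2,2-dimethyl-1,3-dioxolan-4-yl]-5-[(1E,5Z)-6-iodo-2-methylhepta-1,5-dien-1-yl]-3-methylideneoxolan-2-one (H6/H7 cis) | C=C1C(=O)O[C@@H](/C=C(\C)CC/C=C(/C)I)[C@H]1[C@@H]2COC(C)(C)O2 | intermediate
15 | (4R,5S)-4-[(1R)-1,2-dihydroxyethyl]-5-[(1E,5Z)-6-iodo-2-methylhepta-1,5-dien-1-yl]-3-methylideneoxolan-2-one | C=C1C(=O)O[C@@H](/C=C(\C)CC/C=C(/C)I)[C@H]1[C@@H](O)CO | intermediate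
16 | (S)-3-bromo-2-methylpropan-1-ol | BrC[C@@H](C)CO | starting material
17 | (S)-(3-bromo-2-methylpropoxy)(tert-butyl)diphenylsilane | BrC[C@@H](C)CO[Si](c1ccccc1)(c1ccccc1)C(C)(C)C | intermediate
18 | Grignard reagent of 17 | Br[Mg]C[C@@H](C)CO[Si](c1ccccc1)(c1ccccc1)C(C)(C)C | intermediate (not isolated)
19 | (3R)-4-[(tert-butyldiphenylsilyl)oxy]-3-methylbutanoic acid | OC(=O)C[C@@H](C)CO[Si](c1ccccc1)(c1ccccc1)C(C)(C)C | intermediate
20 | O9 ester of 15 with 19 (C8 carbinol free, 8R) | C=C1C(=O)O[C@@H](/C=C(\C)CC/C=C(/C)I)[C@H]1[C@@H](O)COC(=O)C[C@@H](C)CO[Si](c1ccccc1)(c1ccccc1)C(C)(C)C | intermediate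
21 | C8 triflate of 20 | C=C1C(=O)O[C@@H](/C=C(\C)CC/C=C(/C)I)[C@H]1[C@@H](OS(=O)(=O)C(F)(F)F)COC(=O)C[C@@H](C)CO[Si](c1ccccc1)(c1ccccc1)C(C)(C)C | intermediate (not isolated)
22 | 1,3-dioxolan-2-ylium triflate spanning O8 and O9 (C8 inverted) | C=C1C(=O)O[C@@H](/C=C(\C)CC/C=C(/C)I)[C@H]1[C@H]2COC(C[C@@H](C)CO[Si](c3ccccc3)(c3ccccc3)C(C)(C)C)=[O+]2.[O-]S(=O)(=O)C(F)(F)F | intermediate (not isolated)
23 | 2-hydroxy-1,3-dioxolane (hemiorthoester) from 22 | C=C1C(=O)O[C@@H](/C=C(\C)CC/C=C(/C)I)[C@H]1[C@H]2COC(O)(C[C@@H](C)CO[Si](c3ccccc3)(c3ccccc3)C(C)(C)C)O2 | intermediate (not isolated)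
24 | O8 ester with free primary 9-OH (8S) | C=C1C(=O)O[C@@H](/C=C(\C)CC/C=C(/C)I)[C@H]1[C@@H](CO)OC(=O)C[C@@H](C)CO[Si](c1ccccc1)(c1ccccc1)C(C)(C)C | intermediate
25 | C9 aldehyde of 24 | C=C1C(=O)O[C@@H](/C=C(\C)CC/C=C(/C)I)[C@H]1[C@@H](C=O)OC(=O)C[C@@H](C)CO[Si](c1ccccc1)(c1ccccc1)C(C)(C)C | intermediate
26 | (Z)-alkenylchromium(III) dichloride derived from 25 | C=C1C(=O)O[C@@H](/C=C(\C)CC/C=C(/C)[Cr](Cl)Cl)[C@H]1[C@@H](C=O)OC(=O)C[C@@H](C)CO[Si](c1ccccc1)(c1ccccc1)C(C)(C)C | intermediate (not isolated)
27 | (6S,7S,8S,9R,1(10)Z,4E)-8-{[(3R)-4-(tert-butyldiphenylsilyloxy)-3-methylbutanoyl]oxy}-9-hydroxygermacra-1(10),4,11(13)-trien-12,6-olide | C=C1C(=O)O[C@H]2/C=C(\C)CC/C=C(/C)[C@@H](O)[C@@H](OC(=O)C[C@@H](C)CO[Si](c3ccccc3)(c3ccccc3)C(C)(C)C)[C@@H]12 | intermediate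
28 | (6S,7S,8S,9R,1(10)Z,4E)-9-hydroxy-8-{[(3R)-4-hydroxy-3-methylbutanoyl]oxy}germacra-1(10),4,11(13)-trien-12,6-olide | C=C1C(=O)O[C@H]2/C=C(\C)CC/C=C(/C)[C@@H](O)[C@@H](OC(=O)C[C@@H](C)CO)[C@@H]12 | intermediate
29 | 13-(dimethylamino)-11,13-dihydro-28 (C11 undefined) | CN(C)CC1C(=O)O[C@H]2/C=C(\C)CC/C=C(/C)[C@@H](O)[C@@H](OC(=O)C[C@@H](C)CO)[C@@H]12 | intermediate
30 | O4' acrylate of 29 | CN(C)CC1C(=O)O[C@H]2/C=C(\C)CC/C=C(/C)[C@@H](O)[C@@H](OC(=O)C[C@@H](C)COC(=O)C=C)[C@@H]12 | intermediate
31 | palmitic acid (hexadecanoic acid) | CCCCCCCCCCCCCCCC(=O)O | starting material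
32 | N-hydroxyphthalimide | ON1C(=O)c2ccccc2C1=O | starting material
33 | 1,3-dioxoisoindolin-2-yl hexadecanoate | CCCCCCCCCCCCCCCC(=O)ON1C(=O)c2ccccc2C1=O | intermediate
34 | pentadecyl radical | [CH2]CCCCCCCCCCCCCC | intermediate (not isolated)
35 | C2'' radical formed by addition of 34 to 30 | CN(C)CC1C(=O)O[C@H]2/C=C(\C)CC/C=C(/C)[C@@H](O)[C@@H](OC(=O)C[C@@H](C)COC(=O)[CH]CCCCCCCCCCCCCCCC)[C@@H]12 | intermediate (not isolated)
36 | 13-(dimethylamino)-11,13-dihydro derivative of the target | CN(C)CC1C(=O)O[C@H]2/C=C(\C)CC/C=C(/C)[C@@H](O)[C@@H](OC(=O)C[C@@H](C)COC(=O)CCCCCCCCCCCCCCCCC)[C@@H]12 | intermediate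
37 | 13-(trimethylammonio)-11,13-dihydro derivative of the target, iodide | C[N+](C)(C)CC1C(=O)O[C@H]2/C=C(\C)CC/C=C(/C)[C@@H](O)[C@@H](OC(=O)C[C@@H](C)COC(=O)CCCCCCCCCCCCCCCCC)[C@@H]12.[I-] | intermediate (not isolated)
38 | CNP0114940.1, (6S,7S,8S,9R,1(10)Z,4E)-9-hydroxy-8-{[(3R)-3-methyl-4-(octadecanoyloxy)butanoyl]oxy}germacra-1(10),4,11(13)-trien-12,6-olide | C=C1C(=O)O[C@H]2/C=C(\C)CC/C=C(/C)[C@@H](O)[C@@H](OC(=O)C[C@@H](C)COC(=O)CCCCCCCCCCCCCCCCC)[C@@H]12 | target

## Step count and risks

Total step count: 21.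
Longest linear sequence: 16 steps from geranyl acetate (steps 1–5, 8, 9, 12–18, 20, 21).

Steps most likely to fail:

1. **Step 8.** The allylchromium reagent may undergo reductive 1,4-elimination with loss of the dioxolane oxygen. Alternatively, the facial selectivity at C7 relative to C8 may be poor, or the syn preference may erode.
   The fallback sets out from bromide 11 (with enal 7). Palladium-catalysed borylation with B2pin2 converts 11 into the isolable pinacol allylboronate F1, which cannot eliminate. Its closed, type-I allylboration of 7 under a chiral BINOL-derived phosphoric acid carries the alkene geometry (C8 cis to CH2B) into the syn adduct. The catalyst, not the C8 centre alone, then chooses the aldehyde face. Aqueous work-up gives hydroxy ester 13, where the route is rejoined.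

2. **Step 13.** The triflate may be lost by E2 elimination towards the allylic C7–H before the ester can participate. Alternatively, the hemiorthoester may open unselectively, with drift of the acyl group back to O9.
   The fallback sets out from diol 15 (with acid 19). Selective silylation of O9 (TESCl, 2,6-lutidine, −78 °C) gives the primary triethylsilyl ether F2. Mitsunobu esterification with 19 (PPh3, DIAD, toluene) brings in the acyl group intermolecularly with inversion at C8, giving the doubly silylated ester F3. Mild acid (AcOH/THF/H2O) removes only the triethylsilyl group, and the route is rejoined at 24.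

3. **Step 15.** Facial selectivity at the aldehyde may be poor under the constraints of the forming ten-membered ring, so that the wrong C9 configuration prevails.
   The fallback sets out from aldehyde 25. The cyclisation product is taken on as the 9-epimeric alcohol F4, alone or mixed with 27. It is oxidised with MnO2 to the C9 enone F5. C9 is then set by hydride delivery instead of C–C bond formation, using Corey–Bakshi–Shibata reduction with catecholborane at low temperature under reagent control, which spares the conjugated lactone. The route is rejoined at 27.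

Further compounds
F1 | step 8 | methyl (2E)-3-[(4R)-2,2-dimethyl-1,3-dioxolan-4-yl]-2-[(4,4,5,5-tetramethyl-1,3,2-dioxaborolan-2-yl)methyl]prop-2-enoate | COC(=O)/C(CB1OC(C)(C)C(C)(C)O1)=C/[C@@H]2COC(C)(C)O2
F2 | step 13 | O9 triethylsilyl ether of 15 | C=C1C(=O)O[C@@H](/C=C(\C)CC/C=C(/C)I)[C@H]1[C@@H](O)CO[Si](CC)(CC)CC
F3 | step 13 | O8 ester (8S) of F2 with 19, O9 triethylsilyl ether | C=C1C(=O)O[C@@H](/C=C(\C)CC/C=C(/C)I)[C@H]1[C@@H](CO[Si](CC)(CC)CC)OC(=O)C[C@@H](C)CO[Si](c1ccccc1)(c1ccccc1)C(C)(C)C
F4 | step 15 | 9-epimer (9S) of 27 | C=C1C(=O)O[C@H]2/C=C(\C)CC/C=C(/C)[C@H](O)[C@@H](OC(=O)C[C@@H](C)CO[Si](c3ccccc3)(c3ccccc3)C(C)(C)C)[C@@H]12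
F5 | step 15 | 9-oxo analogue (enone) of 27 | C=C1C(=O)O[C@H]2/C=C(\C)CC/C=C(/C)C(=O)[C@@H](OC(=O)C[C@@H](C)CO[Si](c3ccccc3)(c3ccccc3)C(C)(C)C)[C@@H]12
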